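## Structural features

The target 15 is a tetrahydrofuran (ring atoms O1, C2, C3, C4, C5) with unsubstituted methylenes at C2 and C5. C3 and C4 each carry a secondary benzylic carbinol carbon (Ca on C3, Cb on C4) bonded to a 4-hydroxy-3-methoxyphenyl ring. The four stereocentres are contiguous along Ca–C3–C4–Cb: Ca is S, C3 and C4 are both R (substituents trans on the ring) and Cb is R. Because the ring carbons share one descriptor while the carbinol carbons have opposite ones, the two arms are diastereomeric (C3/Ca unlike, C4/Cb like); the molecule has no C2 axis and the two carbinols cannot come from one symmetric event. The fragile parts are the two p-hydroxybenzylic alcohols (ionisation to quinone methides under acid, C–O hydrogenolysis) and the electron-rich guaiacyl rings (oxidation). The ring has no functional group apart from the ether, so the real difficulty is stereochemical: absolute configuration, the trans ring and the unsymmetrical carbinol pair. Ca and Cb are 1,4-related through the C3–C4 bond, so a temporary Ca=Cb double bond makes Ca, C3, C4 and Cb the four carbons of a cyclobutene fused to the tetrahydrofuran at C3–C4. That cyclobutene is necessarily cis-fused and meso, and its double bond is a latent pair of aryl ketones; the key step exploits this.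

## Logic of the disconnections

15 from 14. The two phenolic O–H bonds are traced back to O–CH2Ph bonds. Free phenols para to benzylic oxygen would not survive the oxidative and basic steps, and the benzyl ethers are already present in commercial 1. The forward step must cleave the aryl benzyl ethers without hydrogenolysis of the Ca–O and Cb–O bonds.

14 from 13. The Ca–O–H bond is traced back to Ca–O–Si. The silyl group separates the two carbinols in time, and it is removed before debenzylation so that fluoride never meets a free phenol para to a benzylic oxygen. The forward step must not be acidic.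

13 from 12. The Cb–H bond is cut, which turns the Cb carbinol into an aryl carbonyl group. Cb has the opposite descriptor to Ca, so it needs its own step with a reagent of opposite sense; the gain is one stereocentre fewer and a carbonyl that makes C4 acidic. The forward step needs reagent control over the intrinsic facial bias.

12 from 10 through 11. The Ca–O–Si bond is cut and the C4–H bond is re-formed on the other face (trans back to cis). A cis 3,4-arrangement is what a four-membered ring delivers, and C4 is the only ring carbon next to a carbonyl. The forward step must cap the hydroxyl first, because 10 is expected to rest as a cyclic hemiketal, and it relies on the trans isomer being the more stable.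

10 from 9. The Ca–H bond is cut, giving a second aryl carbonyl group. The two carbonyls become enantiotopic and 9 is achiral (meso), so all absolute stereochemistry traces back to one catalyst. The forward step must pick one of two enantiotopic carbonyls, attack one face and stop after one reduction.

9 from 7 through 8. The two C=O bonds are reconnected as the Ca=Cb double bond. Both carbonyls then come from one alkene, and the four-membered ring fixes C3 and C4 cis. The forward cleavage must prefer the strained tetrasubstituted alkene to the electron-rich arenes and must leave the cis arrangement unepimerised.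

7 from 5 and 6. The bonds Ca–C3 and Cb–C4 are cut. These are the two bonds that join the aryl-bearing carbons to the ring, and cutting both gives two symmetric, achiral partners, one of which already contains the heterocycle. The forward step is a cross (2+2) cycloaddition that must outrun trimerisation of 5 and isomerisation of 6.

5 from 1 and 2 through 3 and 4. The two C(sp)–C(aryl) bonds are cut. The two-carbon unit then comes from 2 and both aryl groups from one commercial bromide. The forward step is a double coupling with desilylation in the same flask on an electron-rich aryl bromide.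

## Other disconnections considered

Alternative 1: The cut goes through the ring bonds C2–C3 and C4–C5, removing O1 with both methylene carbons as a three-atom unit. In the forward direction a non-stabilised carbonyl ylide, released by fluoride from chloromethyl (trimethylsilyl)methyl ether A2, would add in a (3+2) cycloaddition across the E double bond of the (S)-γ-silyloxy enone A1. The product would be the trans-3-aroyl-4-[(S)-aryl(silyloxy)methyl]tetrahydrofuran A3, which is identical with 12.
- In favour: the trans ring relationship follows stereospecifically from the E alkene, and Ca is set beforehand by a routine asymmetric reduction of an acyclic ketone. No group-selective mono-reduction, no epimerisation and no ozone near electron-rich arenes are needed; on these three points the alternative is the better plan.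
- Against: the absolute configuration of C3 and C4 would rest on the facial preference that the γ-silyloxy centre imposes on a small, very reactive dipole, which is expected to be modest. A2 is a volatile alkylating α-chloro ether normally used in excess, and fluoride is basic enough to threaten isomerisation of A1 through its dienolate. A1 itself needs an asymmetric step and an estimated four or five operations.
- Comparison: structurally both plans converge on the same compound (A3 = 12), so the endgame with its reagent-controlled second reduction is equal. Mechanistically the alternative relies on 1,2-induction in a dipolar cycloaddition, the chosen plan on enantiotopic-group selection in a meso compound followed by thermodynamic epimerisation. In step count the chosen plan reaches 12 in five steps and the alternative is judged equal at best.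

Alternative 2: The cut is at the two benzylic C–O bonds, with the ring oxygen and methylenes traced back to the carboxyl groups of (2R,3R)-2,3-bis(4-benzyloxy-3-methoxybenzyl)succinic acid A4. In the forward direction constant-current anodic oxidation would turn each electron-rich benzyl group into a benzylic cation that the γ-carboxylate captures, giving the cis-fused exo,exo bis-lactone A5. Reduction of both lactones and ether closure between the two new primary carbinol carbons would then give the trans-tetrahydrofuran.
- In favour: two C–H bonds are oxidised directly with electricity as the reagent, no chiral reagent is needed once A4 is enantiopure, and all four stereocentres are present after one step. In atom economy the alternative is better than the chosen plan.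
- Against: A5 is C2-symmetric, so after reduction and ether closure both carbinol carbons would be S, whereas 15 needs S at Ca and R at Cb. One benzylic centre would have to be inverted afterwards at a position prone to ionisation. The ether closure must also distinguish two primary from two secondary benzylic hydroxyls, and benzyl aryl ethers and guaiacyl rings are themselves oxidisable at the anode.
- Comparison: structurally the alternative sets both benzylic C–O bonds at once but only in the symmetric sense, whereas the two separate reductions of the chosen plan allow the unsymmetrical pair. Mechanistically it is benzylic cation trapping under exo control against a metallacycle and reagent-controlled hydride transfers. With the synthesis of A4, reduction, selective cyclisation, inversion and deprotection, the count would exceed the eight steps of the chosen plan.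

Alternative 3: The cut is at the ring bond C3–C4 together with both benzylic C–O bonds. In the forward direction visible-light irradiation of Ru(bpz)3(PF6)2 under air would oxidise one styrene unit of bis[(E)-3-(4-benzyloxy-3-methoxyphenyl)allyl] ether A6 to its radical cation. This would cyclise onto the second styrene and take up molecular oxygen at both benzylic carbons, giving the trans-fused endoperoxide A7; O–O reduction would then give the 1,4-diol.
- In favour: one step would form the C3–C4 bond, the tetrahydrofuran and both C–O bonds from a substrate only two or three operations from commercial material. O–O cleavage and debenzylation might be merged in one hydrogenation. In bond-forming efficiency and raw step count the alternative is clearly better than the chosen plan.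
- Against: the photocatalyst carries no chiral information, so A7 is racemic and a resolution would be needed. The relative configuration of A7 again leads to a diol with the same descriptor at both carbinol carbons, an epimer of 15, so a mono-inversion is required as well. Competing (2+2) closure to a cyclobutane and over-oxidation of the guaiacyl rings are further concerns.
- Comparison: structurally more of the molecule is built per step (better), but with the wrong carbinol pairing and no absolute control (worse). Mechanistically it is radical-cation cyclisation with oxygen capture against a cobalt metallacycle; both are limited by chemoselectivity, so the risk at the key step itself is equal. The route is shorter to the racemic epimer but longer than the chosen one once resolution and inversion are added.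

Key step: step 2

Assumption: in both oxazaborolidine reductions the aryl group is taken to act as the larger carbonyl substituent, as in acetophenone-type ketones, and the catalyst enantiomer is chosen so that the S carbinol is formed in step 4 and the R carbinol in step 6; if the intrinsic bias of 9 were opposite, the two catalyst enantiomers would be used in the reverse order, which converges on the same 15.

## Route

Step 1
Reactants: 1 1-(benzyloxy)-4-bromo-2-methoxybenzene (2 equiv); 2 trimethylsilylacetylene
Product: 5 1,2-bis[4-(benzyloxy)-3-methoxyphenyl]ethyne, via aryl(trimethylsilyl)alkyne 3 (not isolated), via terminal arylalkyne 4 (not isolated)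
Conditions: PdCl2(PPh3)2 (5 mol %), CuI (10 mol %), DBU, H2O, MeCN, 80 °C
Reagents that add atoms: none
Why: One-pot double Sonogashira coupling: 1 adds oxidatively to zerovalent palladium and couples with the copper acetylide of 2 to give 3, DBU/water cleaves the C–Si bond to 4, and 4 couples with a second molecule of 1. No stereocentre is formed.

Step 2
Reactants: 5 1,2-bis[4-(benzyloxy)-3-methoxyphenyl]ethyne; 6 2,5-dihydrofuran
Product: 7 (1R,5S)-6,7-bis[4-(benzyloxy)-3-methoxyphenyl]-3-oxabicyclo[3.2.0]hept-6-ene (meso, cis-fused)
Conditions: CoBr2 (10 mol %), 1,3-bis(diphenylphosphino)propane (10 mol %), Zn (20 mol %), ZnI2 (20 mol %), CH2Cl2, 25 °C, alkene in fivefold excess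
Reagents that add atoms: none
Why: Zinc reduces the CoBr2–diphosphine complex to monovalent cobalt, which ZnI2 renders cationic; 5 and 6 bind and cyclise oxidatively to a cobaltacyclopentene, and C(sp2)–C(sp3) reductive elimination releases 7 and returns the catalyst. The closest known reaction type is the cobalt-catalysed (2+2) cycloaddition of internal aryl alkynes with cyclopentene and related cyclic cis-alkenes to cyclobutenes. The only ring closed is the cyclobutene, formed by contraction of the five-membered metallacycle through reductive elimination, a formal (2+2) cycloaddition and not a polar ring closure. The two new stereocentres C1 and C5 arise by addition of both alkyne carbons to one face of the cis-alkene, and a four-membered ring fused to a five-membered ring can only be cis; since 7 is meso, no absolute control is needed. The selectivity required is chemoselectivity: cross-cycloaddition over cyclotrimerisation of 5, β-hydride elimination from the metallacycle and migration of the double bond of 6. The excess of inexpensive 6, the wide-bite-angle diphosphine that favours reductive elimination, the non-coordinating solvent and the absence of propargylic hydrogens in 5 should secure it.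

Step 3
Reactants: 7 (1R,5S)-6,7-bis[4-(benzyloxy)-3-methoxyphenyl]-3-oxabicyclo[3.2.0]hept-6-ene
Product: 9 [(3R,4S)-tetrahydrofuran-3,4-diyl]bis{[4-(benzyloxy)-3-methoxyphenyl]methanone} (meso cis-diketone), via bicyclic ozonide 8 (not isolated)
Conditions: O3, CH2Cl2, −78 °C (Sudan Red 7B end point); then PPh3, −78 to 25 °C
Reagents that add atoms: ozone, [O-][O+]=O
Why: Ozonolysis: ozone adds to the strained, electron-rich tetrasubstituted C6=C7 bond much faster than to the arenes or benzyl ethers, the tethered carbonyl oxide and ketone close to ozonide 8, and PPh3 reduces it to the 1,4-diketone. The ring-fusion carbons are untouched, so the cis (meso) relationship is kept, and the neutral work-up avoids epimerisation and furan formation.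

Step 4
Reactants: 9 [(3R,4S)-tetrahydrofuran-3,4-diyl]bis{[4-(benzyloxy)-3-methoxyphenyl]methanone}
Product: 10 {(3S,4R)-4-[(S)-[4-(benzyloxy)-3-methoxyphenyl](hydroxy)methyl]tetrahydrofuran-3-yl}[4-(benzyloxy)-3-methoxyphenyl]methanone (cis; expected to equilibrate with its cis-fused lactol tautomer)
Conditions: 1-methyl-3,3-diphenyltetrahydro-1H,3H-pyrrolo[1,2-c][1,3,2]oxazaborole (20 mol %, enantiomer chosen for 10), catecholborane (1.05 equiv), toluene/CH2Cl2, −78 to −40 °C; pH 7 buffer
Reagents that add atoms: none
Why: Desymmetrising CBS reduction: the catalyst delivers hydride to the face that gives the S carbinol, and only at the carbonyl on the R-configured ring carbon is this also the face remote from the neighbouring cis-aroyl group (Felkin–Anh matched), so that carbonyl should react preferentially and set Ca (S) and the identity of C3 (R). Catecholborane leaves a boronate with no residual hydride, which limits over-reduction, and reduction at the other carbonyl gives a separable diastereomer, not the enantiomer.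

Step 5
Reactants: 10 {(3S,4R)-4-[(S)-[4-(benzyloxy)-3-methoxyphenyl](hydroxy)methyl]tetrahydrofuran-3-yl}[4-(benzyloxy)-3-methoxyphenyl]methanone
Product: 12 {(3R,4R)-4-[(S)-[4-(benzyloxy)-3-methoxyphenyl](tert-butyldimethylsilyloxy)methyl]tetrahydrofuran-3-yl}[4-(benzyloxy)-3-methoxyphenyl]methanone (trans), via cis-silyloxy ketone 11 (not isolated)
Conditions: TBSCl, imidazole, DMF, 25 °C; then MeOH, DBU, 25 °C
Reagents that add atoms: tert-butyldimethylsilyl chloride, CC(C)(C)[Si](C)(C)Cl
Why: Silylation of the secondary hydroxyl in the open hydroxy ketone form removes the lactol sink; DBU then enolises the only acidic position, C4 next to the carbonyl, and reprotonation equilibrates to the less strained 3,4-trans arrangement (base-mediated epimerisation). Ca and C3 carry no acidic hydrogen and are unaffected.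

Step 6
Reactants: 12 {(3R,4R)-4-[(S)-[4-(benzyloxy)-3-methoxyphenyl](tert-butyldimethylsilyloxy)methyl]tetrahydrofuran-3-yl}[4-(benzyloxy)-3-methoxyphenyl]methanone
Product: 13 (R)-[4-(benzyloxy)-3-methoxyphenyl]{(3R,4R)-4-[(S)-[4-(benzyloxy)-3-methoxyphenyl](tert-butyldimethylsilyloxy)methyl]tetrahydrofuran-3-yl}methanol
Conditions: 1-methyl-3,3-diphenyltetrahydro-1H,3H-pyrrolo[1,2-c][1,3,2]oxazaborole (0.5–1.0 equiv, the enantiomer that gives the R carbinol), BH3·SMe2, THF, −20 °C, slow addition of 12; aqueous NH4Cl
Reagents that add atoms: none
Why: CBS reduction with the enantiomeric catalyst delivers hydride to the opposite carbonyl face and should give the R carbinol at Cb under reagent control, against the modest Felkin–Anh bias of the trans ketone. The high catalyst loading and slow addition of 12 suppress uncatalysed reduction.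

Step 7
Reactants: 13 (R)-[4-(benzyloxy)-3-methoxyphenyl]{(3R,4R)-4-[(S)-[4-(benzyloxy)-3-methoxyphenyl](tert-butyldimethylsilyloxy)methyl]tetrahydrofuran-3-yl}methanol
Product: 14 (S)-[4-(benzyloxy)-3-methoxyphenyl]{(3R,4R)-4-[(R)-[4-(benzyloxy)-3-methoxyphenyl](hydroxy)methyl]tetrahydrofuran-3-yl}methanol
Conditions: Bu4NF, THF, 0 to 25 °C
Reagents that add atoms: none
Why: Fluoride-induced cleavage of the Si–O bond (desilylation); the benzyl ethers and all four stereocentres should be untouched under these non-acidic conditions.

Step 8
Reactants: 14 (S)-[4-(benzyloxy)-3-methoxyphenyl]{(3R,4R)-4-[(R)-[4-(benzyloxy)-3-methoxyphenyl](hydroxy)methyl]tetrahydrofuran-3-yl}methanol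
Product: 15 (S)-(4-hydroxy-3-methoxyphenyl){(3R,4R)-4-[(R)-hydroxy(4-hydroxy-3-methoxyphenyl)methyl]tetrahydrofuran-3-yl}methanol
Conditions: H2 (1 atm), Pd/C (10 %), EtOAc/EtOH, 25 °C
Reagents that add atoms: none
Why: Hydrogenolysis of the two aryl benzyl ethers; under neutral conditions O-debenzylation of phenol ethers is much faster than cleavage of the secondary benzylic C–OH bonds. No stereocentre is touched.

## Compound list

1 | 1-(benzyloxy)-4-bromo-2-methoxybenzene | COc1cc(Br)ccc1OCc1ccccc1 | starting material
2 | trimethylsilylacetylene | C#C[Si](C)(C)C | starting material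
3 | {[4-(benzyloxy)-3-methoxyphenyl]ethynyl}trimethylsilane | COc1cc(C#C[Si](C)(C)C)ccc1OCc1ccccc1 | intermediate (not isolated)
4 | 1-(benzyloxy)-4-ethynyl-2-methoxybenzene | COc1cc(C#C)ccc1OCc1ccccc1 | intermediate (not isolated)
5 | 1,2-bis[4-(benzyloxy)-3-methoxyphenyl]ethyne | COc1cc(C#Cc2ccc(OCc3ccccc3)c(OC)c2)ccc1OCc1ccccc1 | intermediate
6 | 2,5-dihydrofuran | C1=CCOC1 | starting material
7 | (1R,5S)-6,7-bis[4-(benzyloxy)-3-methoxyphenyl]-3-oxabicyclo[3.2.0]hept-6-ene (meso, cis-fused) | COc1cc(C2=C(c3ccc(OCc4ccccc4)c(OC)c3)[C@H]3COC[C@H]32)ccc1OCc1ccccc1 | intermediate
8 | 1,7-bis[4-(benzyloxy)-3-methoxyphenyl]-4,8,9,10-tetraoxatricyclo[5.2.1.0(2,6)]decane (ozonide; tetrahydrofuran cis-fused, orientation of the trioxolane relative to it not fixed) | COc1cc(C23OOC(c4ccc(OCc5ccccc5)c(OC)c4)(O2)[C@H]4COC[C@H]43)ccc1OCc1ccccc1 | intermediate (not isolated)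
9 | [(3R,4S)-tetrahydrofuran-3,4-diyl]bis{[4-(benzyloxy)-3-methoxyphenyl]methanone} (meso, cis) | COc1cc(C(=O)[C@H]2COC[C@H]2C(=O)c2ccc(OCc3ccccc3)c(OC)c2)ccc1OCc1ccccc1 | intermediate
10 | {(3S,4R)-4-[(S)-[4-(benzyloxy)-3-methoxyphenyl](hydroxy)methyl]tetrahydrofuran-3-yl}[4-(benzyloxy)-3-methoxyphenyl]methanone (cis) | COc1cc([C@@H](O)[C@H]2COC[C@H]2C(=O)c2ccc(OCc3ccccc3)c(OC)c2)ccc1OCc1ccccc1 | intermediate
11 | {(3S,4R)-4-[(S)-[4-(benzyloxy)-3-methoxyphenyl](tert-butyldimethylsilyloxy)methyl]tetrahydrofuran-3-yl}[4-(benzyloxy)-3-methoxyphenyl]methanone (cis) | COc1cc([C@@H](O[Si](C)(C)C(C)(C)C)[C@H]2COC[C@H]2C(=O)c2ccc(OCc3ccccc3)c(OC)c2)ccc1OCc1ccccc1 | intermediate (not isolated)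
12 | {(3R,4R)-4-[(S)-[4-(benzyloxy)-3-methoxyphenyl](tert-butyldimethylsilyloxy)methyl]tetrahydrofuran-3-yl}[4-(benzyloxy)-3-methoxyphenyl]methanone (trans) | COc1cc([C@@H](O[Si](C)(C)C(C)(C)C)[C@H]2COC[C@@H]2C(=O)c2ccc(OCc3ccccc3)c(OC)c2)ccc1OCc1ccccc1 | intermediate
13 | (R)-[4-(benzyloxy)-3-methoxyphenyl]{(3R,4R)-4-[(S)-[4-(benzyloxy)-3-methoxyphenyl](tert-butyldimethylsilyloxy)methyl]tetrahydrofuran-3-yl}methanol | COc1cc([C@@H](O[Si](C)(C)C(C)(C)C)[C@H]2COC[C@@H]2[C@@H](O)c2ccc(OCc3ccccc3)c(OC)c2)ccc1OCc1ccccc1 | intermediate
14 | (S)-[4-(benzyloxy)-3-methoxyphenyl]{(3R,4R)-4-[(R)-[4-(benzyloxy)-3-methoxyphenyl](hydroxy)methyl]tetrahydrofuran-3-yl}methanol | COc1cc([C@@H](O)[C@H]2COC[C@@H]2[C@@H](O)c2ccc(OCc3ccccc3)c(OC)c2)ccc1OCc1ccccc1 | intermediate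
15 | (S)-(4-hydroxy-3-methoxyphenyl){(3R,4R)-4-[(R)-hydroxy(4-hydroxy-3-methoxyphenyl)methyl]tetrahydrofuran-3-yl}methanol | COc1cc([C@@H](O)[C@H]2COC[C@@H]2[C@@H](O)c2ccc(O)c(OC)c2)ccc1O | target

## Step count and least certain steps

Total step count: 8. Longest linear sequence: 8 steps (1 to 15).

Step 2 (key step). The most likely failure is that β-hydride elimination from the cobaltacycle, cobalt-hydride migration of the double bond of 6 towards the enol ether, or cyclotrimerisation of 5 outruns reductive elimination. The allylic hydrogens of 6 are activated by the ring oxygen, and this alkene has not been used in the reaction. Fallback: a change from metallacycle catalysis to an excited-state cycloaddition. Irradiation (Pyrex-filtered, about 300–350 nm) of 5 in degassed 6 as solvent should give the cyclobutene by the known photocycloaddition of diarylalkynes with alkenes. It would be stopped at partial conversion to protect the stilbene-like chromophore of the product. It sets out from 5 and 6 and returns at 7; no new compound is made (F0).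

Step 3. Over-oxidation of the guaiacyl rings or of the benzyl ether methylenes by ozone may compete, and the strained ozonide may fragment abnormally, because the substrate carries four electron-rich sites besides the alkene. Fallback: a two-stage cleavage without ozone, setting out from 7. Dihydroxylation with OsO4 (catalytic) and N-methylmorpholine N-oxide in acetone/water on the convex face should give the meso 6,7-bis[4-(benzyloxy)-3-methoxyphenyl]-3-oxabicyclo[3.2.0]heptane-6,7-diol F1. Glycol cleavage with Pb(OAc)4 in CH2Cl2 at 0 °C then returns to the route at 9.

Step 4. Three processes may fail here: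
- The discrimination between the two enantiotopic carbonyls may be insufficient, if the matched and mismatched rates differ too little.
- Face selectivity may erode, because the ring carbon is not much smaller than the aryl group.
- The second carbonyl may be reduced as well.

The first problem costs yield but not enantiopurity, since the by-product is a diastereomer. Fallback: reagent control by a stoichiometric chiral chloroborane in place of catalysis. B-chlorodiisopinocampheylborane (the enantiomer that gives the S carbinol, the (−)-reagent if the aryl group stays the larger substituent) in THF at −25 °C with diethanolamine work-up transfers a β-hydrogen through a reagent-bound cyclic transition state and has no achiral background. It sets out from 9 and returns at 10; no new compound is made (F0).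

Step 6. The catalyst may fail to override the substrate's own facial preference (mismatched pairing), or uncatalysed borane reduction may compete, giving the wrong configuration at Cb. Fallback: accept substrate control and invert, setting out from 12. Reduction with LiBH(s-Bu)3 in THF at −78 °C should give the Felkin–Anh epimer (S)-[4-(benzyloxy)-3-methoxyphenyl]{(3R,4R)-4-[(S)-[4-(benzyloxy)-3-methoxyphenyl](tert-butyldimethylsilyloxy)methyl]tetrahydrofuran-3-yl}methanol F2. Mitsunobu inversion (4-nitrobenzoic acid, PPh3, diisopropyl azodicarboxylate, low temperature to limit ionisation of the electron-rich benzylic centre) gives the (R)-4-nitrobenzoate of 13 F3. Methanolysis (K2CO3, MeOH) returns to the route at 13.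

Step 8. Hydrogenolysis may go on to cleave the benzylic C–OH bonds, or the product may ionise on the catalyst surface, once the phenols are free and para to the carbinols. Fallback: change the phenol protecting group before any benzylic alcohol is free, setting out from 12.
- Hydrogenolysis of 12 (H2, Pd/C, EtOAc) gives the bis-phenol {(3R,4R)-4-[(S)-(tert-butyldimethylsilyloxy)(4-hydroxy-3-methoxyphenyl)methyl]tetrahydrofuran-3-yl}(4-hydroxy-3-methoxyphenyl)methanone F4.
- Silylation (TBSCl, imidazole, DMF) gives the tris-silyl ketone {(3R,4R)-4-[(S)-(tert-butyldimethylsilyloxy)[4-(tert-butyldimethylsilyloxy)-3-methoxyphenyl]methyl]tetrahydrofuran-3-yl}[4-(tert-butyldimethylsilyloxy)-3-methoxyphenyl]methanone F5.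
- Reduction under the conditions of step 6 gives the tris-silyl alcohol (R)-[4-(tert-butyldimethylsilyloxy)-3-methoxyphenyl]{(3R,4R)-4-[(S)-(tert-butyldimethylsilyloxy)[4-(tert-butyldimethylsilyloxy)-3-methoxyphenyl]methyl]tetrahydrofuran-3-yl}methanol F6.
- Global desilylation (Bu4NF buffered with AcOH, THF) returns to the route at 15.

## Further compounds

F0 | step 2 | none | none
F1 | step 3 | meso 6,7-bis[4-(benzyloxy)-3-methoxyphenyl]-3-oxabicyclo[3.2.0]heptane-6,7-diol (cis-fused; hydroxyls cis to each other and anti to the tetrahydrofuran ring) | O[C@]1(c2ccc(OCc3ccccc3)c(OC)c2)[C@@](O)(c2ccc(OCc3ccccc3)c(OC)c2)[C@H]2COC[C@H]21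
F0 | step 4 | none | none
F2 | step 6 | (S)-[4-(benzyloxy)-3-methoxyphenyl]{(3R,4R)-4-[(S)-[4-(benzyloxy)-3-methoxyphenyl](tert-butyldimethylsilyloxy)methyl]tetrahydrofuran-3-yl}methanol | COc1cc([C@@H](O[Si](C)(C)C(C)(C)C)[C@H]2COC[C@@H]2[C@H](O)c2ccc(OCc3ccccc3)c(OC)c2)ccc1OCc1ccccc1
F3 | step 6 | (R)-[4-(benzyloxy)-3-methoxyphenyl]{(3R,4R)-4-[(S)-[4-(benzyloxy)-3-methoxyphenyl](tert-butyldimethylsilyloxy)methyl]tetrahydrofuran-3-yl}methyl 4-nitrobenzoate | COc1cc([C@@H](O[Si](C)(C)C(C)(C)C)[C@H]2COC[C@@H]2[C@@H](OC(=O)c2ccc(cc2)[N+](=O)[O-])c2ccc(OCc3ccccc3)c(OC)c2)ccc1OCc1ccccc1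
F4 | step 8 | {(3R,4R)-4-[(S)-(tert-butyldimethylsilyloxy)(4-hydroxy-3-methoxyphenyl)methyl]tetrahydrofuran-3-yl}(4-hydroxy-3-methoxyphenyl)methanone | COc1cc([C@@H](O[Si](C)(C)C(C)(C)C)[C@H]2COC[C@@H]2C(=O)c2ccc(O)c(OC)c2)ccc1O
F5 | step 8 | {(3R,4R)-4-[(S)-(tert-butyldimethylsilyloxy)[4-(tert-butyldimethylsilyloxy)-3-methoxyphenyl]methyl]tetrahydrofuran-3-yl}[4-(tert-butyldimethylsilyloxy)-3-methoxyphenyl]methanone | COc1cc([C@@H](O[Si](C)(C)C(C)(C)C)[C@H]2COC[C@@H]2C(=O)c2ccc(O[Si](C)(C)C(C)(C)C)c(OC)c2)ccc1O[Si](C)(C)C(C)(C)C
F6 | step 8 | (R)-[4-(tert-butyldimethylsilyloxy)-3-methoxyphenyl]{(3R,4R)-4-[(S)-(tert-butyldimethylsilyloxy)[4-(tert-butyldimethylsilyloxy)-3-methoxyphenyl]methyl]tetrahydrofuran-3-yl}methanol | COc1cc([C@@H](O[Si](C)(C)C(C)(C)C)[C@H]2COC[C@@H]2[C@@H](O)c2ccc(O[Si](C)(C)C(C)(C)C)c(OC)c2)ccc1O[Si](C)(C)C(C)(C)C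
A1 | alternative 1 | (S,E)-1,4-bis[4-(benzyloxy)-3-methoxyphenyl]-4-(tert-butyldimethylsilyloxy)but-2-en-1-one | COc1cc([C@@H](O[Si](C)(C)C(C)(C)C)/C=C/C(=O)c2ccc(OCc3ccccc3)c(OC)c2)ccc1OCc1ccccc1
A2 | alternative 1 | chloromethyl (trimethylsilyl)methyl ether | C[Si](C)(C)COCCl
A3 | alternative 1 | {(3R,4R)-4-[(S)-[4-(benzyloxy)-3-methoxyphenyl](tert-butyldimethylsilyloxy)methyl]tetrahydrofuran-3-yl}[4-(benzyloxy)-3-methoxyphenyl]methanone (identical with 12) | COc1cc([C@@H](O[Si](C)(C)C(C)(C)C)[C@H]2COC[C@@H]2C(=O)c2ccc(OCc3ccccc3)c(OC)c2)ccc1OCc1ccccc1
A4 | alternative 2 | (2R,3R)-2,3-bis[4-(benzyloxy)-3-methoxybenzyl]succinic acid | COc1cc(C[C@@H](C(=O)O)[C@H](C(=O)O)Cc2ccc(OCc3ccccc3)c(OC)c2)ccc1OCc1ccccc1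
A5 | alternative 2 | exo,exo-4,8-bis[4-(benzyloxy)-3-methoxyphenyl]-3,7-dioxabicyclo[3.3.0]octane-2,6-dione (cis-fused, C2-symmetric, enantiomer as drawn) | COc1cc([C@H]2OC(=O)[C@H]3[C@@H]2C(=O)O[C@@H]3c2ccc(OCc3ccccc3)c(OC)c2)ccc1OCc1ccccc1
A6 | alternative 3 | bis[(E)-3-[4-(benzyloxy)-3-methoxyphenyl]prop-2-en-1-yl] ether | COc1cc(/C=C/COC/C=C/c2ccc(OCc3ccccc3)c(OC)c2)ccc1OCc1ccccc1
A7 | alternative 3 | trans-fused 1,4-bis[4-(benzyloxy)-3-methoxyphenyl]hexahydrofuro[3,4-d][1,2]dioxine (racemic, relative configuration as drawn) | COc1cc([C@H]2OO[C@H](c3ccc(OCc4ccccc4)c(OC)c3)[C@H]3COC[C@@H]32)ccc1OCc1ccccc1
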